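## Structural features

The target is a germacrane-type ten-membered carbocycle (ring A; germacrane numbering C1–C10, methyl C14 on C10, methyl C15 on C4, isopropenyl C11(=C12)–C13 on C7) with two cis-fused trisubstituted oxiranes, across C1–C10 and across C4–C5. Three secondary oxygens are acylated: (Z)-2-methylbut-2-enoates (angelates) on C3 and C8 and an acetate on C9. The eight stereocentres form two runs, C7–C8–C9–C10–C1 and C3–C4–C5. O9 is anti to the C10 oxirane oxygen (erythro), O3 is syn to the C4 oxirane oxygen (threo), O8 and O9 are anti, and the C6 branch on C7 is syn to O8. The fragile groups are the angelates (isomerisation to tiglates under base, nucleophilic catalysis or heat), an acetate next to a free hydroxyl (1,2-acyl shift), and the oxiranes (acid opening, epoxide migration of 2,3-epoxy alkoxides, transannular reactions in the medium ring). The real difficulty is twofold: closing a ten-membered ring that already carries this functionality, and telling three similar secondary oxygens apart so that C9 alone becomes the acetate. The feature used is the unit C8(OH)–C7(H)–C11(=C12H2), a homoallylic alcohol with adjacent stereocentres C7 and C8. It is the retron of a [2,3]-Wittig shift of an O8–C12 allyl ether, and reconnecting O8 to C12 turns ring A into a 13-membered cyclic ether, so ring A can arise by contraction.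

## Logic of the disconnections

**40 ⇒ 37 + 38.** The two angelate C–O bonds (O3–acyl, O8–acyl) are cut first because these esters are the most fragile groups and must see the fewest reagents. The gain is a diol monoacetate with no isomerisable ester, and both acyl groups come from 38, one molecule for each hydroxyl. The forward step must acylate two hindered secondary hydroxyls without Z→E isomerisation and without moving the C9 acetate.

**37 ⇒ 36 ⇒ 34.** The O3–Si bond and the acetyl C–O bond at O9 are cut, leading to an 8,9-diol with O3 masked. The gain is that all three oxygens are differentiated by only one protecting group. The demand is a monoacetylation that chooses O9 over O8.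

**34 ⇒ 32 (through 33).** C7–C8 is cut and O8 is joined to C12, with the C11=C12 methylene becoming the C7=C11 olefin. This is the strategic cut: the ten-membered ring is exchanged for a 13-membered ether, and C7 and C8 are traded for an olefin geometry and one stannane stereocentre. The forward step needs a configurationally defined C8 carbanion, a (Z)-olefin, and a β-oxygen at C9 that cannot be eliminated.

**32 ⇒ 31 ⇒ 30 ⇒ 29.** The O9 acetal and the O3 silyl group are adjusted and the C4–C5 oxirane is removed to a (Z)-allylic alcohol. The cut is placed here because a free O3 next to a (Z)-trisubstituted olefin can direct the epoxidation to the syn (threo) face. The demand is face selectivity on the macrocycle, with no reaction at the C7=C11 olefin.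

**29 ⇒ 28 ⇒ 27 ⇒ 26.** C3–C4 is cut into an aldehyde and a (Z)-alkenyl iodide within one chain. This opens the 13-membered ring at a bond whose formation tolerates tin, acetal and oxirane. The C3 configuration is not entrusted to the ring closure; it is erased at 28 and reset under catalyst control. The demand is a neutral macrocyclisation that keeps the alkenyl geometry.

**26 ⇒ 25 ⇒ 24 ⇒ 23 + 10.** The O8–C12 ether bond is cut, dividing the chain into two halves of similar size. The demand is an O-alkylation of an α-hydroxystannane that neither loses tin nor scrambles the (Z)-allyl unit.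

**23 ⇒ 22 ⇒ 18 + 19.** The C8–Sn bond is cut by way of the acylstannane, so that C8 is set by a chiral hydride and not by the facial bias of an α-alkoxy aldehyde. The demand is that C9, now α to a carbonyl, keeps its configuration.

**18 ⇒ 17 ⇒ 16 ⇒ 14 + 15.** C8–C9 is cut into an epoxy aldehyde and a vinyl nucleophile whose extra carbon is later removed. The demand is anti addition next to the oxirane.

**14 ⇒ 13 ⇒ 12 ⇒ 11 ⇒ 1 + 7.** The oxirane C–O bonds are removed to a primary (Z)-allylic alcohol (reagent-controlled epoxidation), and the C1=C10 olefin is cut by a Z-selective phosphonate olefination. The gain is two purchasable pieces.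

**10 ⇒ 9 ⇒ 8 ⇒ 6 + 7 and 6 ⇒ 5 ⇒ 4 ⇒ 1 + 2.** The C7=C11 olefin is cut by the same Z-selective olefination and the C4=C5 iodo-olefin by an α-iodo Wittig reaction. Both halves thus start from 1 and share 7. The demand is that the β,γ-unsaturated aldehyde 6 is used before it isomerises.

## Other disconnections considered

**Alternative 1:** The cuts are C9–C10 and C2–C3, with C4=C5 left for a later ring closure. In the forward key step an allenylboronate, for example the pinacol ester A1, would be hydroborated with (Ipc)2BH, and the reagent so formed would allylate aldehyde A2 and then methacrolein A3 in one flask, giving the acyclic (Z)-diol A4.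
- In its favour: three components are joined at once, both carbinols C9 and C3 are set under reagent control in the bond-forming step, the (Z)-C1=C10 olefin comes with it, and no tin is needed. On the speed of building the acyclic chain, and on setting C3 without a redox correction, it is the better of the two plans.
- Against it: A4 contains seventeen chain carbons, not fifteen; the two terminal CH2 groups would have to be excised in a ring-closing metathesis. That metathesis must form a trisubstituted (Z)-olefin in a ten-membered ring, which is the hard medium-ring closure the chosen plan avoids. The C10-methyl version of the double allylboration is less secure than the parent reaction. Both epoxidations would then run on the ten-membered ring, where the anti epoxy alcohol at C9/C10 is the opposite of what a (Z)-allylic alcohol normally gives.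
- Comparison: it is shorter to the open chain, equal on protecting-group load, and weaker on ring formation and on the C9/C10/C1 array, which the chosen plan sets on acyclic material.

**Alternative 2:** The cut is the C1–O bond of the 1,10-oxirane, the oxygen being reconnected across C9–C10. In the forward step NaH would form the C1 alkoxide of the trans-9,10-epoxy-1-ol A5; it would attack C10 with inversion while the old oxirane opens to the C9 alkoxide, giving A6.
- In its favour: the step is stereospecific, it turns an oxirane derived from an (E)-olefin into the cis-1,10-oxirane, and it frees O9 alone. On the differentiation of O9 from O8 it is the better of the two plans.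
- Against it: this epoxide migration is an equilibrium between two trisubstituted oxiranes and two secondary alkoxides with no clear bias. It needs backside attack at the fully substituted C10 inside a ten-membered ring. It presupposes the ring rather than making it, and the (4Z)-olefin would still have to be epoxidised with O3 blocked.
- Comparison: it is a functional-group tactic, not a ring-forming strategy, so step economy cannot be compared without a ring synthesis. On mechanism the chosen plan is safer, because its 1,10-oxirane comes from an irreversible reagent-controlled epoxidation.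

**Alternative 3:** The cut is C5–C6. In the forward step zinc would insert into the primary C6–I bond of diiodide A7, and Pd(PPh3)4 (zerovalent palladium) would couple the resulting C6 zinc end with the (Z)-alkenyl iodide at C5 of the same chain, closing the ten-membered ring of A8.
- In its favour: the conditions are neutral and tolerate esters, so the C9 acetate and C8 angelate are already in place, and the olefin geometry is retained. On the endgame (no late choice between O8 and O9, fewer steps after ring closure) it is the equal or the better of the chosen plan.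
- Against it: it is a direct end-to-end closure of a ten-membered ring by sp3–sp2 coupling, with oligomerisation, protodemetalation and β-hydride pathways as competitors. A7 must already hold C7, C8, C9, C10, C1 and C3, so the C7/C8 syn pair needs its own stereocontrolled step. An angelate would travel through many steps.
- Comparison: structurally similar fragment work; mechanistically it takes on the entropic and transannular cost that the ring contraction avoids.

Key step: step 25

**Remarks and assumptions before the steps**
- Locants follow germacrane numbering throughout; in the 13-membered ethers the ring runs O8–C8–C9–C10–C1–C2–C3–C4–C5–C6–C7–C11–C12. CIP descriptors refer to these locants; the SMILES strings are decisive. MOP = 2-methoxypropan-2-yl, TBS = tert-butyldimethylsilyl.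
- Consistency check: with the (Z)-C7=C11 olefin and the 8R stannane of 32, inversion at C8 and the exo arrangement lead to the 7R,8S centres of 34 and 40. The structures of 32 and 34 agree with each other and with 40 and are used without correction.
- Assumption: in BINAL-H reductions the tributylstannyl group plays the part of the unsaturated substituent, so the (S)-reagent delivers the 8R carbinol; if the sense were the opposite, the (R)-reagent would be used.
- Assumption: 1 and 7 are purchased.

## Steps

Step 1
Reactants: 1 3-[(tert-butyldimethylsilyl)oxy]propanal; 2 ethyltriphenylphosphonium iodide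
Product: 4 (Z)-tert-butyl[(4-iodopent-3-en-1-yl)oxy]dimethylsilane, via (1-iodoethyl)triphenylphosphonium iodide 3 (not isolated)
Conditions: 2, n-BuLi, THF, rt; I2, −78 °C; NaN(SiMe3)2, −20 °C; then 1, −78 → −20 °C
Reagents that add atoms: iodine, II
Why: α-Iodo Wittig olefination of the Stork–Zhao type; the non-stabilised iodo ylide reacts under kinetic control to put iodine cis to the chain, which fixes the later (4Z) geometry.

Step 2
Reactants: 4 (Z)-tert-butyl[(4-iodopent-3-en-1-yl)oxy]dimethylsilane
Product: 5 (Z)-4-iodopent-3-en-1-ol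
Conditions: camphorsulfonic acid (cat.), MeOH, 0 °C → rt
Reagents that add atoms: none
Why: Acid-catalysed methanolysis of a primary silyl ether; the alkenyl iodide is inert.

Step 3
Reactants: 5 (Z)-4-iodopent-3-en-1-ol
Product: 6 (Z)-4-iodopent-3-enal
Conditions: Dess–Martin periodinane, pyridine, CH2Cl2, 0 °C; used at once
Reagents that add atoms: none
Why: Buffered Dess–Martin oxidation; the β,γ-unsaturated aldehyde is not purified so that it cannot move into conjugation.

Step 4
Reactants: 6 (Z)-4-iodopent-3-enal; 7 ethyl 2-[bis(2,2,2-trifluoroethoxy)phosphoryl]propanoate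
Product: 8 ethyl (2Z,5Z)-6-iodo-2-methylhepta-2,5-dienoate
Conditions: 7, KN(SiMe3)2, 18-crown-6, THF, −78 °C; then 6
Reagents that add atoms: none
Why: Still–Gennari olefination; the electron-poor phosphonate and the dissociated potassium enolate make elimination fast, so the kinetic (Z)-trisubstituted enoate (C12 cis to C6) should dominate.

Step 5
Reactants: 8 ethyl (2Z,5Z)-6-iodo-2-methylhepta-2,5-dienoate
Product: 9 (2Z,5Z)-6-iodo-2-methylhepta-2,5-dien-1-ol
Conditions: i-Bu2AlH (2.2 equiv), CH2Cl2, −78 °C; aq. potassium sodium tartrate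
Reagents that add atoms: none
Why: 1,2-Reduction of the enoate by the aluminium hydride; neither olefin geometry nor the alkenyl iodide is touched at −78 °C.

Step 6
Reactants: 9 (2Z,5Z)-6-iodo-2-methylhepta-2,5-dien-1-ol
Product: 10 (2Z,5Z)-1-bromo-6-iodo-2-methylhepta-2,5-diene
Conditions: CBr4, PPh3, CH2Cl2, 0 °C; used promptly
Reagents that add atoms: carbon tetrabromide, BrC(Br)(Br)Br
Why: Appel bromination; SN2 displacement at the primary allylic carbon under neutral conditions should keep the (Z)-allyl geometry.

Step 7
Reactants: 1 3-[(tert-butyldimethylsilyl)oxy]propanal; 7 ethyl 2-[bis(2,2,2-trifluoroethoxy)phosphoryl]propanoate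
Product: 11 ethyl (Z)-5-[(tert-butyldimethylsilyl)oxy]-2-methylpent-2-enoate
Conditions: 7, KN(SiMe3)2, 18-crown-6, THF, −78 °C; then 1
Reagents that add atoms: none
Why: Still–Gennari olefination as in step 4; it sets the (Z)-C1=C10 olefin (C9 cis to C2).

Step 8
Reactants: 11 ethyl (Z)-5-[(tert-butyldimethylsilyl)oxy]-2-methylpent-2-enoate
Product: 12 (Z)-5-[(tert-butyldimethylsilyl)oxy]-2-methylpent-2-en-1-ol
Conditions: i-Bu2AlH (2.2 equiv), CH2Cl2, −78 °C; aq. potassium sodium tartrate
Reagents that add atoms: none
Why: Ester to primary allylic alcohol by 1,2-reduction; the silyl ether is stable.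

Step 9
Reactants: 12 (Z)-5-[(tert-butyldimethylsilyl)oxy]-2-methylpent-2-en-1-ol
Product: 13 [(2S,3R)-3-{2-[(tert-butyldimethylsilyl)oxy]ethyl}-2-methyloxiran-2-yl]methanol
Conditions: Ti(OiPr)4 (0.1 equiv), L-(+)-diethyl tartrate (0.12 equiv), t-BuOOH, 4 Å MS, CH2Cl2, −20 °C
Reagents that add atoms: tert-butyl hydroperoxide, CC(C)(C)OO
Why: Katsuki–Sharpless asymmetric epoxidation of a primary allylic alcohol; the L-(+)-tartrate delivers oxygen to the face that gives the (2S,3R)-oxirane (the sense known for nerol-type (Z)-alcohols), which sets C10 and C1.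

Step 10
Reactants: 13 [(2S,3R)-3-{2-[(tert-butyldimethylsilyl)oxy]ethyl}-2-methyloxiran-2-yl]methanol
Product: 14 (2R,3R)-3-{2-[(tert-butyldimethylsilyl)oxy]ethyl}-2-methyloxirane-2-carbaldehyde
Conditions: Dess–Martin periodinane, pyridine, CH2Cl2, 0 °C → rt
Reagents that add atoms: none
Why: Dess–Martin oxidation; the aldehyde carbon is attached to a fully substituted oxirane carbon, so no epimerisation is possible.

Step 11
Reactants: 14 (2R,3R)-3-{2-[(tert-butyldimethylsilyl)oxy]ethyl}-2-methyloxirane-2-carbaldehyde; 15 vinylmagnesium bromide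
Product: 16 (S)-1-[(2S,3R)-3-{2-[(tert-butyldimethylsilyl)oxy]ethyl}-2-methyloxiran-2-yl]prop-2-en-1-ol
Conditions: CH2=CHMgBr, THF, −78 °C; aq. NH4Cl
Reagents that add atoms: none
Why: Grignard addition to an α,β-epoxy aldehyde; in the Cornforth-type arrangement (oxirane C–O antiperiplanar to C=O) the nucleophile should approach past the α-methyl group and away from oxirane carbon C1 with its cis chain, which gives the 9,10-anti (erythro) alcohol and so sets C9.

Step 12
Reactants: 16 (S)-1-[(2S,3R)-3-{2-[(tert-butyldimethylsilyl)oxy]ethyl}-2-methyloxiran-2-yl]prop-2-en-1-ol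
Product: 17 tert-butyl(2-{(2R,3R)-3-[(S)-1-[(2-methoxypropan-2-yl)oxy]prop-2-en-1-yl]-3-methyloxiran-2-yl}ethoxy)dimethylsilane (9-O-MOP ether of 16)
Conditions: 2-methoxypropene, pyridinium p-toluenesulfonate (cat.), CH2Cl2, 0 °C
Reagents that add atoms: 2-methoxypropene, COC(C)=C
Why: Acid-catalysed addition of the alcohol to an enol ether gives a mixed ketal with no new stereocentre; unlike a silyl ether it cannot migrate to a neighbouring alkoxide later, and it comes off under very mild acid.

Step 13
Reactants: 17 9-O-MOP ether of 16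
Product: 18 (R)-2-[(2-methoxypropan-2-yl)oxy]-2-[(2R,3R)-3-{2-[(tert-butyldimethylsilyl)oxy]ethyl}-2-methyloxiran-2-yl]acetaldehyde
Conditions: O3, CH2Cl2, pyridine, −78 °C; PPh3
Reagents that add atoms: ozone, [O-][O+]=O
Why: Ozonolysis of the only olefin with reductive work-up; pyridine keeps the medium non-acidic for the ketal, and the aldehyde is used crude.

Step 14
Reactants: 18 (R)-2-[(2-methoxypropan-2-yl)oxy]-2-[(2R,3R)-3-{2-[(tert-butyldimethylsilyl)oxy]ethyl}-2-methyloxiran-2-yl]acetaldehyde; 19 tributyltin hydride
Product: 22 (R)-2-[(2-methoxypropan-2-yl)oxy]-2-[(2R,3R)-3-{2-[(tert-butyldimethylsilyl)oxy]ethyl}-2-methyloxiran-2-yl]-1-(tributylstannyl)ethan-1-one, via tributylstannyllithium 20 (not isolated), via lithium stannyl alkoxide 21 (not isolated)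
Conditions: 19, LiN(i-Pr)2, THF, 0 °C; 18, −78 °C; 1,1'-(azodicarbonyl)dipiperidine, −78 → 0 °C
Reagents that add atoms: none
Why: Stannyl anion addition to the aldehyde, then hydride transfer from the lithium alkoxide to the azo compound (Mukaiyama-type oxidation) gives the acylstannane; this is the known route to acylstannanes, and the low temperature limits enolisation towards C9.

Step 15
Reactants: 22 acylstannane
Product: 23 (1R,2R)-2-[(2-methoxypropan-2-yl)oxy]-2-[(2R,3R)-3-{2-[(tert-butyldimethylsilyl)oxy]ethyl}-2-methyloxiran-2-yl]-1-(tributylstannyl)ethan-1-ol (8R,9R,10R,1R)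
Conditions: (S)-BINAL-H [LiAlH(OEt)((S)-1,1'-bi-2-naphtholate)], THF, −78 °C; aq. potassium sodium tartrate
Reagents that add atoms: none
Why: Reagent-controlled BINAL-H reduction of an acylstannane, the standard entry to enantioenriched α-hydroxystannanes; the 8R carbinol is also the Felkin–Anh product of the α-alkoxy ketone (O8 and O9 syn in the chain that ends at tin), so reagent and substrate should cooperate.

Step 16
Reactants: 23 α-hydroxystannane; 10 (2Z,5Z)-1-bromo-6-iodo-2-methylhepta-2,5-diene
Product: 24 open-chain (8R,9R,10R,1R)-stannyl allyl ether: 8-O-[(2Z,5Z)-6-iodo-2-methylhepta-2,5-dien-1-yl], 9-O-MOP, 3-O-TBS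
Conditions: KN(SiMe3)2, THF, −78 °C; 10, 18-crown-6, −78 → −40 °C
Reagents that add atoms: none
Why: Williamson etherification by SN2 at the primary allylic bromide; the dissociated potassium alkoxide is alkylated cold so that ether formation outruns loss of the stannyl group, and the ketal on O9 cannot migrate to O8.

Step 17
Reactants: 24 open-chain stannyl allyl ether
Product: 25 the corresponding primary alcohol (3-OH free; 9-O-MOP, alkenyl iodide and stannane unchanged)
Conditions: Bu4NF, THF, 0 °C
Reagents that add atoms: none
Why: Fluoride cleavage of the primary silyl ether; the ketal, oxirane, α-alkoxystannane and alkenyl iodide are all stable to fluoride.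

Step 18
Reactants: 25 primary alcohol
Product: 26 the C3 aldehyde (β,γ-epoxy aldehyde bearing the (Z)-alkenyl iodide)
Conditions: Dess–Martin periodinane, pyridine, CH2Cl2, 0 °C; filtered and used at once
Reagents that add atoms: none
Why: Buffered Dess–Martin oxidation is non-basic, which is needed because a β,γ-epoxy aldehyde eliminates to the hydroxy enal with base; it goes straight into the next step.

Step 19
Reactants: 26 C3 aldehyde
Product: 27 13-membered stannyl allyl ether, (4Z,7Z)-diene, 3-hydroxy (both C3 epimers), 9-O-MOP, 1,10-epoxide (1R,8R,9R,10R)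
Conditions: CrCl2 (15 equiv), NiCl2 (1 mol% of Cr), DMSO–THF, rt, 0.003 M
Reagents that add atoms: none
Why: Nozaki–Hiyama–Kishi reaction: zerovalent nickel inserts into the alkenyl iodide, the alkenyl group passes to chromium and adds to the aldehyde under neutral conditions with retention of the (Z) geometry. Ring closures of this size are well within its scope; no selectivity at C3 is required here.

Step 20
Reactants: 27 macrocyclic allylic alcohol (C3 epimers)
Product: 28 the macrocyclic (4Z)-enone (3-oxo)
Conditions: MnO2, CH2Cl2, rt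
Reagents that add atoms: none
Why: MnO2 oxidises only the allylic alcohol and is neutral, so the skipped dienone is not pushed into conjugation; the uncontrolled C3 centre is removed.

Step 21
Reactants: 28 macrocyclic enone
Product: 29 (3S)-allylic alcohol of the 13-membered ether (1R,3S,8R,9R,10R)
Conditions: (R)-Me-CBS [(R)-1-methyl-3,3-diphenyltetrahydro-1H,3H-pyrrolo[1,2-c][1,3,2]oxazaborole] (1 equiv), BH3·SMe2, THF, −40 °C; MeOH
Reagents that add atoms: none
Why: Corey–Bakshi–Shibata reduction; the α-methyl alkenyl group acts as the large substituent, so the (R)-catalyst should deliver hydride to give the 3S alcohol under catalyst control.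

Step 22
Reactants: 29 (3S)-allylic alcohol
Product: 30 4,5-epoxy-3-ol of the 13-membered ether (1R,3S,4R,5S,8R,9R,10R)
Conditions: Ti(OiPr)4 (0.3 equiv), t-BuOOH, 4 Å MS, CH2Cl2, −20 °C
Reagents that add atoms: tert-butyl hydroperoxide, CC(C)(C)OO
Why: Hydroxyl-directed epoxidation through a titanium alkoxide–peroxide complex; A(1,3) strain with the cis C6 substituent holds the C3–H in the olefin plane, so oxygen arrives syn to O3 and gives the threo epoxy alcohol. The C7=C11 olefin has no directing hydroxyl and is left.

Step 23
Reactants: 30 4,5-epoxy-3-ol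
Product: 31 3-O-TBS ether (1R,3S,4S,5S,8R,9R,10R)
Conditions: TBSCl, imidazole, DMF, 35 °C
Reagents that add atoms: tert-butyldimethylsilyl chloride, CC(C)(C)[Si](C)(C)Cl
Why: Standard silylation of a secondary alcohol; the chloride/imidazole system is chosen over the triflate so that the ketal on O9 is not attacked.

Step 24
Reactants: 31 3-O-TBS, 9-O-MOP macrocycle
Product: 32 13-membered (Z)-allyl stannyl ether, 9-OH free, 3-O-TBS (1R,3S,4S,5S,8R,9R,10S)
Conditions: pyridinium p-toluenesulfonate (cat.), MeOH, 0 °C
Reagents that add atoms: none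
Why: Transketalisation removes the mixed ketal under acid too weak to open the oxiranes, cleave the silyl ether or trigger loss of tin from the β-hydroxystannane.

Step 25
Reactants: 32 13-membered stannyl allyl ether
Product: 34 (1R,3S,4S,5S,7R,8S,9S,10S)-3-[(tert-butyldimethylsilyl)oxy]-1,10:4,5-diepoxygermacr-11(12)-ene-8,9-diol, via C8-lithio lithium alkoxide 33 (not isolated)
Conditions: n-BuLi (2.5 equiv), THF, −78 → −40 °C; H2O
Reagents that add atoms: none
Why: The first equivalent of n-BuLi converts the 9-hydroxyl into its lithium alkoxide and the second exchanges tin for lithium at C8 with retention, giving the configurationally stable α-alkoxy organolithium 33, whose β-oxygen is an oxido group and cannot leave. The carbanion attacks C7 of the allyl ether in a suprafacial [2,3]-sigmatropic (Still–Wittig) shift through a five-membered envelope: C7–C8 forms, O8–C12 breaks and the C11=C12 methylene appears. The closest known reaction type is the [2,3]-Wittig ring contraction of 13-membered allylic ethers to ten-membered carbocycles, here started by tin–lithium exchange. Ring A is closed by contraction (13 → 10 members) and not by end-to-end cyclisation. C8 is controlled by the stannane stereocentre, which reacts with inversion (8R in 32, 8S in 34). C7 is controlled by the (Z) geometry of C7=C11 together with the exo position of C9 on the envelope, which places C9 and C6 gauche on the forming bond and gives the 7,8-syn pair (7R); the C13 methyl on the central allyl carbon disfavours the endo alternative. The step needs the [2,3] shift to beat the [1,2] shift (low temperature), β-elimination (blocked by the lithium alkoxide on O9) and attack on the C1–C10 oxirane (its nearer carbon C10 is fully substituted, and the shift is fast at −78 °C).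

Step 26
Reactants: 34 8,9-diol
Product: 36 (1R,3S,4S,5S,7R,8S,9S,10R)-9-acetoxy-3-[(tert-butyldimethylsilyl)oxy]-1,10:4,5-diepoxygermacr-11(12)-en-8-ol, via cyclic 8,9-orthoacetate 35 (not isolated)
Conditions: MeC(OMe)3, pyridinium p-toluenesulfonate (cat.), CH2Cl2, rt; then AcOH–H2O (4:1), 0 °C
Reagents that add atoms: trimethyl orthoacetate, CC(OC)(OC)OC; water, O
Why: Regioselective monoacylation through a cyclic orthoester; kinetic hydrolysis of the hemi-orthoester cleaves the bond to the less hindered oxygen, which should leave the acetate on O9 (next to the fully substituted C10). The weak acids used should not open the oxiranes or move the ester.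

Step 27
Reactants: 36 9-acetate, 3-O-TBS
Product: 37 (1R,3S,4R,5S,7R,8S,9S,10R)-9-acetoxy-1,10:4,5-diepoxygermacr-11(12)-ene-3,8-diol
Conditions: HF·pyridine, pyridine, THF, 0 °C → rt
Reagents that add atoms: none
Why: Buffered HF·pyridine removes the secondary silyl ether without generating an alkoxide, so the acetate does not migrate from O9 to O8; such oxiranes tolerate this reagent.

Step 28
Reactants: 37 3,8-diol 9-acetate; 38 angelic acid [(Z)-2-methylbut-2-enoic acid] (one molecule for each of the two hydroxyls)
Product: 40 (1R,3S,4S,5S,7R,8S,9S,10R)-9-acetoxy-1,10:4,5-diepoxygermacr-11(12)-ene-3,8-diyl bis[(Z)-2-methylbut-2-enoate] (target CNP0220329.1), via angelic 2,4,6-trichlorobenzoic anhydride 39 (not isolated)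
Conditions: 38 (excess), 2,4,6-trichlorobenzoyl chloride, Et3N, toluene, rt; then 37, 75 °C
Reagents that add atoms: angelic acid (the second molecule of 38, which esterifies the other hydroxyl), C/C=C(/C)C(=O)O
Why: Yamaguchi-type esterification through the mixed anhydride without a nucleophilic amine catalyst, the established way to make angelates with little Z→E isomerisation; the hindered aroyl carbonyl directs both hydroxyls to the angeloyl carbonyl. Each hydroxyl consumes one molecule of 39, so both angeloyl groups are delivered in the same operation.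

## Compound list

1 | 3-[(tert-butyldimethylsilyl)oxy]propanal | O=CCCO[Si](C)(C)C(C)(C)C | starting material
2 | ethyltriphenylphosphonium iodide | CC[P+](c1ccccc1)(c1ccccc1)c1ccccc1.[I-] | starting material
3 | (1-iodoethyl)triphenylphosphonium iodide | CC(I)[P+](c1ccccc1)(c1ccccc1)c1ccccc1.[I-] | intermediate (not isolated)
4 | (Z)-tert-butyl[(4-iodopent-3-en-1-yl)oxy]dimethylsilane | I/C(C)=C\CCO[Si](C)(C)C(C)(C)C | intermediate
5 | (Z)-4-iodopent-3-en-1-ol | I/C(C)=C\CCO | intermediate
6 | (Z)-4-iodopent-3-enal | I/C(C)=C\CC=O | intermediate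
7 | ethyl 2-[bis(2,2,2-trifluoroethoxy)phosphoryl]propanoate | CCOC(=O)C(C)P(=O)(OCC(F)(F)F)OCC(F)(F)F | starting material
8 | ethyl (2Z,5Z)-6-iodo-2-methylhepta-2,5-dienoate | CCOC(=O)/C(C)=C\C/C=C(/C)I | intermediate
9 | (2Z,5Z)-6-iodo-2-methylhepta-2,5-dien-1-ol | OC/C(C)=C\C/C=C(/C)I | intermediate
10 | (2Z,5Z)-1-bromo-6-iodo-2-methylhepta-2,5-diene | BrC/C(C)=C\C/C=C(/C)I | intermediate
11 | ethyl (Z)-5-[(tert-butyldimethylsilyl)oxy]-2-methylpent-2-enoate | CCOC(=O)/C(C)=C\CCO[Si](C)(C)C(C)(C)C | intermediate
12 | (Z)-5-[(tert-butyldimethylsilyl)oxy]-2-methylpent-2-en-1-ol | OC/C(C)=C\CCO[Si](C)(C)C(C)(C)C | intermediate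
13 | [(2S,3R)-3-{2-[(tert-butyldimethylsilyl)oxy]ethyl}-2-methyloxiran-2-yl]methanol | CC(C)(C)[Si](C)(C)OCC[C@H]1O[C@@]1(C)CO | intermediate
14 | (2R,3R)-3-{2-[(tert-butyldimethylsilyl)oxy]ethyl}-2-methyloxirane-2-carbaldehyde | CC(C)(C)[Si](C)(C)OCC[C@H]1O[C@@]1(C)C=O | intermediate
15 | vinylmagnesium bromide | C=C[Mg]Br | starting material
16 | (S)-1-[(2S,3R)-3-{2-[(tert-butyldimethylsilyl)oxy]ethyl}-2-methyloxiran-2-yl]prop-2-en-1-ol | CC(C)(C)[Si](C)(C)OCC[C@H]1O[C@@]1(C)[C@@H](O)C=C | intermediate
17 | tert-butyl(2-{(2R,3R)-3-[(S)-1-[(2-methoxypropan-2-yl)oxy]prop-2-en-1-yl]-3-methyloxiran-2-yl}ethoxy)dimethylsilane | CC(C)(C)[Si](C)(C)OCC[C@H]1O[C@@]1(C)[C@@H](OC(C)(C)OC)C=C | intermediate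
18 | (R)-2-[(2-methoxypropan-2-yl)oxy]-2-[(2R,3R)-3-{2-[(tert-butyldimethylsilyl)oxy]ethyl}-2-methyloxiran-2-yl]acetaldehyde | CC(C)(C)[Si](C)(C)OCC[C@H]1O[C@@]1(C)[C@@H](OC(C)(C)OC)C=O | intermediate
19 | tributyltin hydride | CCCC[SnH](CCCC)CCCC | starting material
20 | tributylstannyllithium | [Li][Sn](CCCC)(CCCC)CCCC | intermediate (not isolated)
21 | lithium alkoxide of the α-hydroxystannane from 18 (both C8 epimers) | CC(C)(C)[Si](C)(C)OCC[C@H]1O[C@@]1(C)[C@@H](OC(C)(C)OC)C(O[Li])[Sn](CCCC)(CCCC)CCCC | intermediate (not isolated)
22 | (R)-2-[(2-methoxypropan-2-yl)oxy]-2-[(2R,3R)-3-{2-[(tert-butyldimethylsilyl)oxy]ethyl}-2-methyloxiran-2-yl]-1-(tributylstannyl)ethan-1-one | CC(C)(C)[Si](C)(C)OCC[C@H]1O[C@@]1(C)[C@@H](OC(C)(C)OC)C(=O)[Sn](CCCC)(CCCC)CCCC | intermediate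
23 | (1R,2R)-2-[(2-methoxypropan-2-yl)oxy]-2-[(2R,3R)-3-{2-[(tert-butyldimethylsilyl)oxy]ethyl}-2-methyloxiran-2-yl]-1-(tributylstannyl)ethan-1-ol | CC(C)(C)[Si](C)(C)OCC[C@H]1O[C@@]1(C)[C@@H](OC(C)(C)OC)[C@@H]([Sn](CCCC)(CCCC)CCCC)O | intermediate
24 | (2Z,5Z)-6-iodo-2-methylhepta-2,5-dien-1-yl ether of 23 (8R,9R,10R,1R; 9-O-MOP, 3-O-TBS) | CC(C)(C)[Si](C)(C)OCC[C@H]1O[C@@]1(C)[C@@H](OC(C)(C)OC)[C@@H]([Sn](CCCC)(CCCC)CCCC)OC/C(C)=C\C/C=C(/C)I | intermediate
25 | primary alcohol from 24 (3-OH) | OCC[C@H]1O[C@@]1(C)[C@@H](OC(C)(C)OC)[C@@H]([Sn](CCCC)(CCCC)CCCC)OC/C(C)=C\C/C=C(/C)I | intermediate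
26 | C3 aldehyde from 25 | O=CC[C@H]1O[C@@]1(C)[C@@H](OC(C)(C)OC)[C@@H]([Sn](CCCC)(CCCC)CCCC)OC/C(C)=C\C/C=C(/C)I | intermediate
27 | 13-membered stannyl allyl ether, (4Z,7Z), 3-hydroxy (C3 epimers), 9-O-MOP, 1,10-epoxide | C1/C(C)=C\C/C=C(C)\C(O)C[C@H]2O[C@@]2(C)[C@@H](OC(C)(C)OC)[C@@H]([Sn](CCCC)(CCCC)CCCC)O1 | intermediate
28 | 13-membered stannyl allyl ether, (4Z,7Z), 3-oxo, 9-O-MOP, 1,10-epoxide | C1/C(C)=C\C/C=C(C)\C(=O)C[C@H]2O[C@@]2(C)[C@@H](OC(C)(C)OC)[C@@H]([Sn](CCCC)(CCCC)CCCC)O1 | intermediate
29 | (1R,3S,8R,9R,10R)-13-membered stannyl allyl ether, (4Z,7Z), 3-ol, 9-O-MOP | C1/C(C)=C\C/C=C(C)\[C@@H](O)C[C@H]2O[C@@]2(C)[C@@H](OC(C)(C)OC)[C@@H]([Sn](CCCC)(CCCC)CCCC)O1 | intermediate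
30 | (1R,3S,4R,5S,8R,9R,10R)-13-membered stannyl allyl ether, 1,10:4,5-diepoxide, 3-ol, 9-O-MOP | C1/C(C)=C\C[C@@H]2O[C@]2(C)[C@@H](O)C[C@H]2O[C@@]2(C)[C@@H](OC(C)(C)OC)[C@@H]([Sn](CCCC)(CCCC)CCCC)O1 | intermediate
31 | (1R,3S,4S,5S,8R,9R,10R)-13-membered stannyl allyl ether, 3-O-TBS, 9-O-MOP | C1/C(C)=C\C[C@@H]2O[C@]2(C)[C@@H](O[Si](C)(C)C(C)(C)C)C[C@H]2O[C@@]2(C)[C@@H](OC(C)(C)OC)[C@@H]([Sn](CCCC)(CCCC)CCCC)O1 | intermediate
32 | (1R,3S,4S,5S,8R,9R,10S)-13-membered (Z)-allyl stannyl ether, 9-OH free, 3-O-TBS (key-step precursor) | C1/C(C)=C\C[C@@H]2O[C@]2(C)[C@@H](O[Si](C)(C)C(C)(C)C)C[C@H]2O[C@@]2(C)[C@@H](O)[C@@H]([Sn](CCCC)(CCCC)CCCC)O1 | intermediate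
33 | C8-lithio, O9-lithium alkoxide derived from 32 | C1/C(C)=C\C[C@@H]2O[C@]2(C)[C@@H](O[Si](C)(C)C(C)(C)C)C[C@H]2O[C@@]2(C)[C@@H](O[Li])[C@@H]([Li])O1 | intermediate (not isolated)
34 | (1R,3S,4S,5S,7R,8S,9S,10S)-3-[(tert-butyldimethylsilyl)oxy]-1,10:4,5-diepoxygermacr-11(12)-ene-8,9-diol (key-step product) | C=C(C)[C@H]1C[C@@H]2O[C@]2(C)[C@@H](O[Si](C)(C)C(C)(C)C)C[C@H]2O[C@@]2(C)[C@@H](O)[C@H]1O | intermediate
35 | cyclic 8,9-(1-methoxyethylidene) orthoacetate of 34 (both orthoester epimers) | C=C(C)[C@H]1C[C@@H]2O[C@]2(C)[C@@H](O[Si](C)(C)C(C)(C)C)C[C@H]2O[C@@]2(C)[C@@H](OC(C)(OC)O3)[C@H]13 | intermediate (not isolated)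
36 | (1R,3S,4S,5S,7R,8S,9S,10R)-9-acetoxy-3-[(tert-butyldimethylsilyl)oxy]-1,10:4,5-diepoxygermacr-11(12)-en-8-ol | C=C(C)[C@H]1C[C@@H]2O[C@]2(C)[C@@H](O[Si](C)(C)C(C)(C)C)C[C@H]2O[C@@]2(C)[C@@H](OC(C)=O)[C@H]1O | intermediate
37 | (1R,3S,4R,5S,7R,8S,9S,10R)-9-acetoxy-1,10:4,5-diepoxygermacr-11(12)-ene-3,8-diol | C=C(C)[C@H]1C[C@@H]2O[C@]2(C)[C@@H](O)C[C@H]2O[C@@]2(C)[C@@H](OC(C)=O)[C@H]1O | intermediate
38 | angelic acid, (Z)-2-methylbut-2-enoic acid | C/C=C(/C)C(=O)O | starting material
39 | angelic 2,4,6-trichlorobenzoic anhydride | C/C=C(/C)C(=O)OC(=O)c1c(Cl)cc(Cl)cc1Cl | intermediate (not isolated)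
40 | (1R,3S,4S,5S,7R,8S,9S,10R)-9-acetoxy-1,10:4,5-diepoxygermacr-11(12)-ene-3,8-diyl bis[(Z)-2-methylbut-2-enoate], CNP0220329.1 | C=C(C)[C@H]1C[C@@H]2O[C@]2(C)[C@@H](OC(=O)/C(C)=C\C)C[C@H]2O[C@@]2(C)[C@@H](OC(C)=O)[C@H]1OC(=O)/C(C)=C\C | target

## Step count and least certain steps

Total step count: 28. Longest linear sequence: 22 steps (steps 7 to 28, from 1); steps 1 to 6 form the side branch that joins at step 16.

**Step 25 (key step).** The most likely failure is poor facial discrimination at C7, because the 13-membered ring may fold the tether into the endo arrangement and give the C7 epimer; a second risk is consumption of the carbanion by the neighbouring C1–C10 oxirane or by a [1,2]-shift on warming. Fallback: contract the ring one stage earlier, on a macrocycle that has neither the C4–C5 oxirane nor the silyl group, and epoxidise afterwards. It sets out from 29. Pyridinium p-toluenesulfonate in methanol would remove the ketal to give the macrocyclic (4Z,7Z) 3,9-diol stannane F1. n-BuLi (3.5 equiv, THF, −78 → −40 °C) would carry it as the trianion through the same Still–Wittig contraction to the ten-membered (4Z)-ene 3,8,9-triol F2. Ti(OiPr)4/t-BuOOH would epoxidise the C4=C5 olefin under direction of the allylic 3-hydroxyl to give the bis-epoxy triol F3. The orthoacetate protocol of step 26, applied to its 8,9-diol, comes back to the route at 37. This variant is two steps shorter but is held in reserve, because it moves the C4–C5 epoxidation onto the ten-membered ring, where the directing effect must compete with ring conformation.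

**Step 16.** The most likely failure is reversal of stannyl carbinol formation once the alkoxide is generated (loss of the tributylstannyl anion, which is then alkylated itself), so that tin is lost before the ether forms. Fallback: make the bond by activating the electrophile and leaving the carbinol neutral. It sets out from 23 and 10: NaI in acetone would convert 10 into (2Z,5Z)-1,6-diiodo-2-methylhepta-2,5-diene F4, and silver oxide Ag2O (monovalent silver) in CH2Cl2 with molecular sieves would join F4 and 23 without any free alkoxide, coming back at 24.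

**Step 14.** The most likely failure is enolisation of the acylstannane towards C9 in the basic oxidation medium, which would erode the C9 configuration or open the oxirane by β-elimination. Fallback: leave out the acyl stage. It sets out from 18: 20 would be added at −78 °C and the alkoxide protonated cold, giving 23 together with its C8 epimer F5 under substrate control; chromatographic separation comes back at 23, at the price of material.

**Step 11.** The most likely failure is poor facial selectivity of the Grignard addition, giving a mixture at C9. Fallback: set C9 by reduction and not by addition. It sets out from 16 as its mixture with the C9 epimer: MnO2 would oxidise the mixture to the epoxy enone 1-[(2R,3R)-3-{2-[(tert-butyldimethylsilyl)oxy]ethyl}-2-methyloxiran-2-yl]prop-2-en-1-one F6, and Zn(BH4)2 (ether, −20 °C), chelated between carbonyl and oxirane oxygen, would deliver hydride to give the anti alcohol, coming back at 16.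

**Step 26.** The most likely failure is wrong regiochemistry in the opening of the hemi-orthoester (acetate on O8), because the steric bias between O8 and O9 is small and the electronic bias points the other way; acid-induced oxirane opening is a lesser risk. Fallback: give up kinetic selection and recycle. It sets out from 34: Ac2O (1 equiv) with 2,4,6-collidine at −20 °C would give 36 together with the 8-acetate F7; after separation F7 would be returned to 34 with K2CO3 in methanol and resubmitted, so the sequence comes back at 36.

**Step 28.** The most likely failures are isomerisation of the activated angeloyl group to the tigloyl group, incomplete acylation of the two hindered hydroxyls, and drift of the acetate from O9 to O8 on heating with amine. Fallback: build the angelates on the substrate by olefination. It sets out from 37: 2-[bis(2,2,2-trifluoroethoxy)phosphoryl]propanoic acid F8 (from 7 by careful saponification with LiOH) would be coupled to both hydroxyls with dicyclohexylcarbodiimide and catalytic 4-(dimethylamino)pyridine to give the bis(phosphonopropionate) F9. KN(SiMe3)2 with 18-crown-6 and acetaldehyde at −78 °C (Still–Gennari olefination, Z-selective; the phosphonate is far more acidic than the acetate) would then come back at 40.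

## Further compounds

F1 | step 25 | 13-membered (4Z,7Z) stannyl allyl ether, 3,9-diol, 1,10-epoxide | C1/C(C)=C\C/C=C(C)\[C@@H](O)C[C@H]2O[C@@]2(C)[C@@H](O)[C@@H]([Sn](CCCC)(CCCC)CCCC)O1
F2 | step 25 | ten-membered (4Z)-1,10-epoxygermacra-4,11(12)-diene-3,8,9-triol | C=C(C)[C@H]1C/C=C(C)\[C@@H](O)C[C@H]2O[C@@]2(C)[C@@H](O)[C@H]1O
F3 | step 25 | 1,10:4,5-diepoxygermacr-11(12)-ene-3,8,9-triol | C=C(C)[C@H]1C[C@@H]2O[C@]2(C)[C@@H](O)C[C@H]2O[C@@]2(C)[C@@H](O)[C@H]1O
F4 | step 16 | (2Z,5Z)-1,6-diiodo-2-methylhepta-2,5-diene | IC/C(C)=C\C/C=C(/C)I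
F5 | step 14 | C8 epimer of 23, (1S,2R)-2-[(2-methoxypropan-2-yl)oxy]-2-[(2R,3R)-3-{2-[(tert-butyldimethylsilyl)oxy]ethyl}-2-methyloxiran-2-yl]-1-(tributylstannyl)ethan-1-ol | CC(C)(C)[Si](C)(C)OCC[C@H]1O[C@@]1(C)[C@@H](OC(C)(C)OC)[C@H]([Sn](CCCC)(CCCC)CCCC)O
F6 | step 11 | 1-[(2R,3R)-3-{2-[(tert-butyldimethylsilyl)oxy]ethyl}-2-methyloxiran-2-yl]prop-2-en-1-one | CC(C)(C)[Si](C)(C)OCC[C@H]1O[C@@]1(C)C(=O)C=C
F7 | step 26 | 8-acetoxy-3-[(tert-butyldimethylsilyl)oxy]-1,10:4,5-diepoxygermacr-11(12)-en-9-ol (regioisomer of 36) | C=C(C)[C@H]1C[C@@H]2O[C@]2(C)[C@@H](O[Si](C)(C)C(C)(C)C)C[C@H]2O[C@@]2(C)[C@@H](O)[C@H]1OC(C)=O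
F8 | step 28 | 2-[bis(2,2,2-trifluoroethoxy)phosphoryl]propanoic acid | CC(C(=O)O)P(=O)(OCC(F)(F)F)OCC(F)(F)F
F9 | step 28 | 3,8-bis-O-{2-[bis(2,2,2-trifluoroethoxy)phosphoryl]propanoyl} derivative of 37 | C=C(C)[C@H]1C[C@@H]2O[C@]2(C)[C@@H](OC(=O)C(C)P(=O)(OCC(F)(F)F)OCC(F)(F)F)C[C@H]2O[C@@]2(C)[C@@H](OC(C)=O)[C@H]1OC(=O)C(C)P(=O)(OCC(F)(F)F)OCC(F)(F)F
A1 | alternative 1 | 2-(buta-2,3-dien-2-yl)-4,4,5,5-tetramethyl-1,3,2-dioxaborolane (allenylboronate, pinacol ester) | C=C=C(C)B1OC(C)(C)C(C)(C)O1
A2 | alternative 1 | α-silyloxy aldehyde carrying C5–C9 with C7 and C8 set | C=CC[C@H](C(C)=C)[C@H](O[Si](C)(C)C(C)(C)C)C=O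
A3 | alternative 1 | methacrolein | C=C(C)C=O
A4 | alternative 1 | acyclic (Z)-9,3-diol (seventeen chain carbons) | C=CC[C@H](C(C)=C)[C@H](O[Si](C)(C)C(C)(C)C)[C@H](O)/C(C)=C\C[C@H](O)C(C)=C
A5 | alternative 2 | trans-9,10-epoxy-1-ol, (4Z)-ene, 3,8-bis-O-PMB | C=C(C)[C@H]1C/C=C(C)\[C@@H](OCc2ccc(OC)cc2)C[C@@H](O)[C@]2(C)O[C@H]2[C@H]1OCc1ccc(OC)cc1
A6 | alternative 2 | cis-1,10-epoxy-9-ol, (4Z)-ene, 3,8-bis-O-PMB | C=C(C)[C@H]1C/C=C(C)\[C@@H](OCc2ccc(OC)cc2)C[C@H]2O[C@@]2(C)[C@@H](O)[C@H]1OCc1ccc(OC)cc1
A7 | alternative 3 | open-chain diiodide (primary C6 iodide, (Z)-C5 alkenyl iodide), 3-O-TES, 9-acetate, 8-angelate | IC[C@H](C(C)=C)[C@H](OC(=O)/C(C)=C\C)[C@H](OC(C)=O)[C@]1(C)O[C@@H]1C[C@H](O[Si](CC)(CC)CC)/C(C)=C\I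
A8 | alternative 3 | (4Z)-1,10-epoxycyclodecene, 3-O-TES, 9-acetate, 8-angelate | C=C(C)[C@H]1C/C=C(C)\[C@@H](O[Si](CC)(CC)CC)C[C@H]2O[C@@]2(C)[C@@H](OC(C)=O)[C@H]1OC(=O)/C(C)=C\C
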